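**Plan**

1. Numbering: ring B is the chromane (O1, C2, C3, C4, C4a, C5–C8, C8a); the chain is Cα (on C6), Cβ, Cγ (on C1' of ring A); ring A has OH on C2' and C4' and the 1,1-dimethylallyl group on C5'.
2. Retrosynthetic cuts: the pyran ring across O1–C2 and C3–C4 (ortho-quinone methide of ring B + isobutene); the C5–prenyl bond (lithiation directed by the CH2NMe2 group that is the precursor of C4); the chain at Cβ–Cγ (alkyl Grignard reagent + ring A aldehyde, the benzylic oxygen leaving through a second ortho-quinone methide that takes up hydride); the C5'–CMe2 bond (Claisen rearrangement of the C4' prenyl ether).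
3. Feature that makes the key step possible: C4 is an unsubstituted benzylic CH2 on C4a, ortho to the ring oxygen O1 on C8a, and C2 is a gem-dimethyl carbon, so O1=C8a–C4a=C4 is a 1-oxadiene and C2–C3 is isobutene. As CH2NMe2 the same carbon first steers the prenyl group to the neighbouring C5, which settles the contiguous C4a/C5/C6 substitution of ring B, the hardest part of the target.
4. Forward order: ring B of homovanillyl alcohol is decorated (Mannich reaction, silylation, C5 prenylation), the pyran ring is closed (step 4) and the side chain becomes a bromide; the chain is then joined to the O-prenyl, O-Boc aldehyde of ring A (step 9); Claisen rearrangement and O-demethylation finish.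
5. Stereochemistry: the target has no stereocentre and no stereogenic double bond; only regio- and chemoselectivity have to be controlled.

Key step: step 4

Remark on the chemistry: small reagents that only deliver a group (dimethylamine, formaldehyde, silyl triflate, prenyl bromide, isobutene, Boc2O) are named under each step and are not numbered; TIPS = triisopropylsilyl.

**Route**

Step 1
Reactants: 1 homovanillyl alcohol (4-(2-hydroxyethyl)-2-methoxyphenol)
Product: 2 Mannich base (2-[(dimethylamino)methyl]-4-(2-hydroxyethyl)-6-methoxyphenol)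
Conditions: Me2NH (40% aq.), CH2O (37% aq.), EtOH, 25 → 60 °C
Reagents that add atoms: dimethylamine CNC; formaldehyde C=O
Why: Phenolic Mannich reaction; the iminium ion should attack the only free position ortho to the hydroxyl (the other ortho position carries OMe, the para position the side chain), which installs the future C4 as CH2NMe2.

Step 2
Reactants: 2 Mannich base
Product: 3 bis-silyl ether (N,N-dimethyl-1-[3-methoxy-2-(triisopropylsilyloxy)-5-(2-triisopropylsilyloxyethyl)phenyl]methanamine)
Conditions: TIPSOTf (2.3 equiv), 2,6-lutidine, CH2Cl2, 0 °C → rt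
Reagents that add atoms: triisopropylsilyl trifluoromethanesulfonate CC(C)[Si](C(C)C)(C(C)C)OS(=O)(=O)C(F)(F)F
Why: Silylation of the phenol and the primary alcohol with a silyl triflate; both bulky ethers should withstand n-BuLi, and the aryl silyl ether is the later fluoride-sensitive trigger.

Step 3
Reactants: 3 bis-silyl ether
Product: 5 prenylated benzylamine (N,N-dimethyl-1-[3-methoxy-6-(3-methylbut-2-enyl)-2-(triisopropylsilyloxy)-5-(2-triisopropylsilyloxyethyl)phenyl]methanamine), via aryllithium 4 (not isolated)
Conditions: n-BuLi (1.5 equiv), Et2O, 0 °C → rt; then CuBr·SMe2 (10 mol %), prenyl bromide, −78 °C → rt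
Reagents that add atoms: prenyl bromide (1-bromo-3-methylbut-2-ene) CC(C)=CCBr
Why: Directed ortho-metalation, in which the CH2NMe2 group binds n-BuLi and delivers it to its only free ortho position (ring C6, the later chromane C5) rather than to the position next to OMe, which is favoured only with chelating diamine additives; copper-catalysed SN2 coupling of the aryllithium with prenyl bromide should give the linear prenyl group.

Step 4
Reactants: 5 prenylated benzylamine
Product: 8 chromane silyl ether (8-methoxy-2,2-dimethyl-5-(3-methylbut-2-enyl)-6-(2-triisopropylsilyloxyethyl)chromane), via ammonium iodide 6 (not isolated), via ortho-quinone methide 7 (not isolated)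
Conditions: MeI, MeCN, rt, then evaporation of excess MeI; CsF (1.5 equiv), isobutene (large excess, condensed in), MeCN, sealed tube, 90 °C
Reagents that add atoms: isobutene (2-methylpropene) CC(C)=C
Why: Exhaustive N-methylation turns the directing group into a leaving group, and fluoride then frees the C8a phenoxide, which expels NMe3 in a 1,4-elimination to give ortho-quinone methide 7 (O=C8a–C4a=C4H2), an electron-poor 1-oxadiene held in reserve as its reversible adducts with NMe3, iodide and fluoride. It is consumed irreversibly by an inverse-electron-demand hetero-Diels–Alder reaction with isobutene, the closest known type being the chromane-forming cycloaddition of phenol-derived ortho-quinone methides (from Mannich bases, salicyl alcohols or ortho-silyloxybenzyl salts) with enol ethers, styrenes and 1,1-disubstituted alkenes. The pyran ring closes in one intermolecular [4+2] event that makes C4–C3 and O1–C2 together and restores the aromaticity of ring B. No stereocentre is formed. The step needs regioselectivity, which the polarisation of both partners secures (the CH2 terminus of isobutene bonds to the electrophilic methide carbon C4, the incipient tertiary centre C2 to oxygen), and chemoselectivity against the C5 prenyl group, secured because an internal [4+2] would place aromatic C4a at a bridgehead and because isobutene is in large excess over the hindered trisubstituted alkenes of other molecules. The primary silyl ether is kept so that no alcohol can add to the methide.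

Step 5
Reactants: 8 chromane silyl ether
Product: 9 chromane alcohol (2-[8-methoxy-2,2-dimethyl-5-(3-methylbut-2-enyl)chroman-6-yl]ethanol)
Conditions: Bu4NF, THF, rt
Reagents that add atoms: none
Why: Fluoride cleavage of the primary silyl ether, driven by the Si–F bond; nothing else in 8 is sensitive to fluoride.

Step 6
Reactants: 9 chromane alcohol
Product: 10 bromide (6-(2-bromoethyl)-8-methoxy-2,2-dimethyl-5-(3-methylbut-2-enyl)chromane)
Conditions: CBr4, PPh3, CH2Cl2, 0 °C
Reagents that add atoms: carbon tetrabromide BrC(Br)(Br)Br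
Why: Appel reaction; bromide displaces the oxyphosphonium group at a primary carbon under neutral conditions that should leave the prenyl group and the chromane untouched.

Step 7
Reactants: 11 2,4-dihydroxybenzaldehyde
Product: 12 prenyl ether (2-hydroxy-4-(3-methylbut-2-enyloxy)benzaldehyde)
Conditions: prenyl bromide (1.05 equiv), K2CO3 (1.0 equiv), acetone, rt → 40 °C
Reagents that add atoms: prenyl bromide (1-bromo-3-methylbut-2-ene) CC(C)=CCBr
Why: Williamson etherification; the 4-OH (para to CHO) is the more acidic and is not tied up in the hydrogen bond to the carbonyl as the 2-OH is, so monoalkylation at O4 should result.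

Step 8
Reactants: 12 prenyl ether
Product: 13 aryl carbonate (tert-butyl 2-formyl-5-(3-methylbut-2-enyloxy)phenyl carbonate)
Conditions: Boc2O, iPr2NEt, DMAP (cat.), THF, rt
Reagents that add atoms: di-tert-butyl dicarbonate CC(C)(C)OC(=O)OC(=O)OC(C)(C)C
Why: DMAP-catalysed O-acylation of the chelated phenol gives the aryl tert-butyl carbonate that drives the cascade of step 9.

Step 9
Reactants: 10 bromide; 13 aryl carbonate
Product: 17 diarylpropane (2-{3-[8-methoxy-2,2-dimethyl-5-(3-methylbut-2-enyl)chroman-6-yl]propyl}-5-(3-methylbut-2-enyloxy)phenol), via Grignard reagent 14 (not isolated), via magnesium alkoxide 15 (not isolated), via ortho-quinone methide 16 (not isolated)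
Conditions: 10, Mg turnings (I2 crystal), THF, rt → 40 °C; add to 13 (1.0 equiv), THF, −78 °C; then NaBH4 (excess), EtOH, −78 °C → rt; aq. NH4Cl
Reagents that add atoms: none
Why: Grignard addition to the aldehyde followed by the anionic ortho-quinone methide cascade of ortho-O-Boc benzylic alkoxides, in which alkoxide 15 takes over the Boc group, the freed phenoxide expels tert-butyl carbonate to give 16, and borohydride adds 1,4 to the methide carbon, so that the Cβ–Cγ bond is made, the benzylic oxygen is removed and the C2' phenol is set free beside the untouched C4' prenyl ether in one flask.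

Step 10
Reactants: 17 diarylpropane
Product: 19 O-methyl kazinol D (4-{3-[8-methoxy-2,2-dimethyl-5-(3-methylbut-2-enyl)chroman-6-yl]propyl}-6-(2-methylbut-3-en-2-yl)benzene-1,3-diol), via dienone 18 (not isolated)
Conditions: N,N-diethylaniline, 190 °C, sealed tube, argon
Reagents that add atoms: none
Why: Aromatic Claisen rearrangement ([3,3]) of the aryl prenyl ether with allyl inversion, so the ring bonds to the dimethyl-substituted terminus; migration should go to C5' (para to the C2' hydroxyl, the less hindered ortho position) and not to C3' between the two oxygens, dienone 18 then enolises, and the basic solvent suppresses acid-induced cyclisation of the product.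

Step 11
Reactants: 19 O-methyl kazinol D
Product: 20 Kazinol D (4-{3-[8-hydroxy-2,2-dimethyl-5-(3-methylbut-2-enyl)chroman-6-yl]propyl}-6-(2-methylbut-3-en-2-yl)benzene-1,3-diol)
Conditions: NaSEt (6 equiv), DMF, 130 °C; then 1 M HCl
Reagents that add atoms: none
Why: SN2 demethylation of the aryl methyl ether by thiolate; the leaving group is an ortho-alkoxy phenoxide, the tertiary chromane ether cannot react by SN2, and the isolated alkenes and the ring A phenoxides should be inert to the thiolate.

**Compound list**

1 | homovanillyl alcohol, 4-(2-hydroxyethyl)-2-methoxyphenol | COc1cc(CCO)ccc1O | starting material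
2 | 2-[(dimethylamino)methyl]-4-(2-hydroxyethyl)-6-methoxyphenol | COc1cc(CCO)cc(CN(C)C)c1O | intermediate
3 | N,N-dimethyl-1-[3-methoxy-2-(triisopropylsilyloxy)-5-(2-triisopropylsilyloxyethyl)phenyl]methanamine | COc1cc(CCO[Si](C(C)C)(C(C)C)C(C)C)cc(CN(C)C)c1O[Si](C(C)C)(C(C)C)C(C)C | intermediate
4 | 6-lithio derivative of 3 (not isolated) | COc1cc(CCO[Si](C(C)C)(C(C)C)C(C)C)c([Li])c(CN(C)C)c1O[Si](C(C)C)(C(C)C)C(C)C | intermediate
5 | N,N-dimethyl-1-[3-methoxy-6-(3-methylbut-2-enyl)-2-(triisopropylsilyloxy)-5-(2-triisopropylsilyloxyethyl)phenyl]methanamine | COc1cc(CCO[Si](C(C)C)(C(C)C)C(C)C)c(CC=C(C)C)c(CN(C)C)c1O[Si](C(C)C)(C(C)C)C(C)C | intermediate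
6 | N,N,N-trimethylammonium iodide of 5 (not isolated) | COc1cc(CCO[Si](C(C)C)(C(C)C)C(C)C)c(CC=C(C)C)c(C[N+](C)(C)C)c1O[Si](C(C)C)(C(C)C)C(C)C.[I-] | intermediate
7 | 2-methoxy-6-methylidene-5-(3-methylbut-2-enyl)-4-(2-triisopropylsilyloxyethyl)cyclohexa-2,4-dien-1-one (not isolated) | COC1=CC(CCO[Si](C(C)C)(C(C)C)C(C)C)=C(CC=C(C)C)C(=C)C1=O | intermediate
8 | 8-methoxy-2,2-dimethyl-5-(3-methylbut-2-enyl)-6-(2-triisopropylsilyloxyethyl)chromane | COc1cc(CCO[Si](C(C)C)(C(C)C)C(C)C)c(CC=C(C)C)c2c1OC(C)(C)CC2 | intermediate
9 | 2-[8-methoxy-2,2-dimethyl-5-(3-methylbut-2-enyl)chroman-6-yl]ethanol | COc1cc(CCO)c(CC=C(C)C)c2c1OC(C)(C)CC2 | intermediate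
10 | 6-(2-bromoethyl)-8-methoxy-2,2-dimethyl-5-(3-methylbut-2-enyl)chromane | COc1cc(CCBr)c(CC=C(C)C)c2c1OC(C)(C)CC2 | intermediate
11 | 2,4-dihydroxybenzaldehyde | O=Cc1ccc(O)cc1O | starting material
12 | 2-hydroxy-4-(3-methylbut-2-enyloxy)benzaldehyde | CC(C)=CCOc1ccc(C=O)c(O)c1 | intermediate
13 | tert-butyl 2-formyl-5-(3-methylbut-2-enyloxy)phenyl carbonate | CC(C)=CCOc1ccc(C=O)c(OC(=O)OC(C)(C)C)c1 | intermediate
14 | 2-[8-methoxy-2,2-dimethyl-5-(3-methylbut-2-enyl)chroman-6-yl]ethylmagnesium bromide (not isolated) | COc1cc(CC[Mg]Br)c(CC=C(C)C)c2c1OC(C)(C)CC2 | intermediate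
15 | bromomagnesium 1-[2-(tert-butoxycarbonyloxy)-4-(3-methylbut-2-enyloxy)phenyl]-3-[8-methoxy-2,2-dimethyl-5-(3-methylbut-2-enyl)chroman-6-yl]propan-1-olate, racemic (not isolated) | CC(C)=CCOc1ccc(C(CCc2cc(OC)c3c(c2CC=C(C)C)CCC(C)(C)O3)O[Mg]Br)c(OC(=O)OC(C)(C)C)c1 | intermediate
16 | 6-{3-[8-methoxy-2,2-dimethyl-5-(3-methylbut-2-enyl)chroman-6-yl]propylidene}-3-(3-methylbut-2-enyloxy)cyclohexa-2,4-dien-1-one (not isolated) | CC(C)=CCOC1=CC(=O)C(=CCCc2cc(OC)c3c(c2CC=C(C)C)CCC(C)(C)O3)C=C1 | intermediate
17 | 2-{3-[8-methoxy-2,2-dimethyl-5-(3-methylbut-2-enyl)chroman-6-yl]propyl}-5-(3-methylbut-2-enyloxy)phenol | CC(C)=CCOc1ccc(CCCc2cc(OC)c3c(c2CC=C(C)C)CCC(C)(C)O3)c(O)c1 | intermediate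
18 | 3-hydroxy-4-{3-[8-methoxy-2,2-dimethyl-5-(3-methylbut-2-enyl)chroman-6-yl]propyl}-6-(2-methylbut-3-en-2-yl)cyclohexa-2,4-dien-1-one, racemic (not isolated) | C=CC(C)(C)C1C=C(CCCc2cc(OC)c3c(c2CC=C(C)C)CCC(C)(C)O3)C(O)=CC1=O | intermediate
19 | 4-{3-[8-methoxy-2,2-dimethyl-5-(3-methylbut-2-enyl)chroman-6-yl]propyl}-6-(2-methylbut-3-en-2-yl)benzene-1,3-diol | C=CC(C)(C)c1cc(CCCc2cc(OC)c3c(c2CC=C(C)C)CCC(C)(C)O3)c(O)cc1O | intermediate
20 | Kazinol D, 4-{3-[8-hydroxy-2,2-dimethyl-5-(3-methylbut-2-enyl)chroman-6-yl]propyl}-6-(2-methylbut-3-en-2-yl)benzene-1,3-diol | C=CC(C)(C)c1cc(CCCc2cc(O)c3c(c2CC=C(C)C)CCC(C)(C)O3)c(O)cc1O | target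

**Step count and risks**

Total steps: 11. Longest linear sequence: 9 steps (steps 1–6, then 9–11); steps 7–8 form the short ring A branch.

Steps most likely to fail:

Step 4. Isobutene is a weak 2π partner, so oligomerisation of the methide or a stepwise cationic closure of the methide carbon onto the neighbouring C5 prenyl group may outrun the cycloaddition. The fallback sets out from 5. The same quaternisation and fluoride protocol is run with 2-methoxypropene at room temperature (enol ethers are the fastest known partners for ortho-quinone methides), which should give the cyclic ketal 2,8-dimethoxy-2-methyl-5-(3-methylbut-2-enyl)-6-(2-triisopropylsilyloxyethyl)chromane F1. AlMe3 (CH2Cl2, −78 → 0 °C) then ionises the ketal to the cyclic oxocarbenium ion and delivers methyl to C2, which comes back to the route at 8.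

Step 3. Lithiation may be slow between the two flanking substituents, or may be misdirected to the position next to the methoxy group. The fallback sets out from 3 and fixes the site by electrophilic substitution para to OMe instead of by coordination. Bromination (NBS, CF3CO2H 1 equiv to mask the amine, MeCN, 0 °C) should give 1-[2-bromo-5-methoxy-6-(triisopropylsilyloxy)-3-(2-triisopropylsilyloxyethyl)phenyl]-N,N-dimethylmethanamine F2. Bromine–lithium exchange (t-BuLi, Et2O, −78 °C) and the same copper-catalysed coupling with prenyl bromide come back to the route at 5.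

Step 9. The alkyl-substituted methide may tautomerise by a 1,5-hydrogen shift to an ortho-hydroxystyrene before hydride arrives, and Wurtz coupling may erode the Grignard formation. The fallback sets out from 10 and 12 and makes the Cβ–Cγ bond by olefination. PPh3 (MeCN, reflux) converts 10 into {2-[8-methoxy-2,2-dimethyl-5-(3-methylbut-2-enyl)chroman-6-yl]ethyl}triphenylphosphonium bromide F3. Its ylide (NaN(SiMe3)2, THF, −78 °C) with the sodium phenoxide of 12 should give the alkene 2-{3-[8-methoxy-2,2-dimethyl-5-(3-methylbut-2-enyl)chroman-6-yl]prop-1-enyl}-5-(3-methylbut-2-enyloxy)phenol F4 as an E/Z mixture. Diimide (2-nitrobenzenesulfonyl hydrazide, Et3N, CH2Cl2, rt) reduces the 1,2-disubstituted alkene much faster than the trisubstituted prenyl alkenes, which comes back to the route at 17.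

**Further compounds**

F1 | step 4 | 2,8-dimethoxy-2-methyl-5-(3-methylbut-2-enyl)-6-(2-triisopropylsilyloxyethyl)chromane (racemic) | COc1cc(CCO[Si](C(C)C)(C(C)C)C(C)C)c(CC=C(C)C)c2c1OC(C)(OC)CC2
F2 | step 3 | 1-[2-bromo-5-methoxy-6-(triisopropylsilyloxy)-3-(2-triisopropylsilyloxyethyl)phenyl]-N,N-dimethylmethanamine | COc1cc(CCO[Si](C(C)C)(C(C)C)C(C)C)c(Br)c(CN(C)C)c1O[Si](C(C)C)(C(C)C)C(C)C
F3 | step 9 | {2-[8-methoxy-2,2-dimethyl-5-(3-methylbut-2-enyl)chroman-6-yl]ethyl}triphenylphosphonium bromide | COc1cc(CC[P+](c3ccccc3)(c3ccccc3)c3ccccc3)c(CC=C(C)C)c2c1OC(C)(C)CC2.[Br-]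
F4 | step 9 | 2-{3-[8-methoxy-2,2-dimethyl-5-(3-methylbut-2-enyl)chroman-6-yl]prop-1-enyl}-5-(3-methylbut-2-enyloxy)phenol (E/Z mixture) | CC(C)=CCOc1ccc(C=CCc2cc(OC)c3c(c2CC=C(C)C)CCC(C)(C)O3)c(O)c1
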